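**Impossible yield.** In red you cannot find product above 27.5% of the substrate charged, since each product takes up one coupling partner and red holds 22.0 mM of it against 80 mM of substrate. The ratio c(coupling partner)/c(substrate) is the partner ceiling; in red the coupling partner is the limiting reagent.

| flask | substrate | coupling partner | free catalyst | second catalyst | remark | time |
|---|---|---|---|---|---|---|
| spring | 13 mM (in portions, 4) | 22 mM | 0.12 mM | 0.20 mM | run made earlier; portions every 8.0 min |  |
| noon | 30 mM (in portions, 4) | 22 mM | 0.12 mM | 0.20 mM | run made earlier; portions every 8.0 min |  |
| autumn | 63 mM (in portions, 4) | 22 mM | 0.12 mM | 0.20 mM | run made earlier; portions every 8.0 min |  |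
| dawn | 20 mM (in portions, 4) | 22 mM | 0.23 mM | 0.20 mM | run made earlier; portions every 8.0 min |  |
| red | 80 mM (in portions, 4) | 22.0 mM | 0.12 mM | 0.60 mM | the portions of substrate follow each other after 8.0 min, the first at the start | 30 min |
| blue | 10 mM (in portions, 4) | 60.0 mM | 0.12 mM | 0.20 mM | the portions of substrate follow each other after 15 min, the first at the start | 30 min |
| teal | 20 mM (in portions, 4) | 22.0 mM | 0.12 mM | 0.20 mM | the portions of substrate follow each other after 8.0 min, the first at the start | 30 min |
| grey | 20 mM (in portions, 4) | 22.0 mM | 0.25 mM | 0.20 mM | the portions of substrate follow each other after 2.5 min, the first at the start | 30 min |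
| ochre | 20 mM (in portions, 4) | 22.0 mM | 0.080 mM | 0.60 mM | the portions of substrate follow each other after 8.0 min, the first at the start | 30 min |
| green | 20 mM (in portions, 4) | 22.0 mM | 0.50 mM | 0.12 mM | the portions of substrate follow each other after 8.0 min, the first at the start | 30 min |

- spring (time / min: product / %): 1.33: 1; 4.00: 8; 8.00: 11; 10.0: 20; 15.0: 26
- noon (time / min: product / %): 1.33: 3; 2.50: 4; 4.00: 6; 8.00: 11; 15.0: 29
- autumn (time / min: product / %): 1.33: 4; 4.00: 1; 8.00: 11; 10.0: 20; 15.0: 22
- dawn (time / min: product / %): 1.33: 9; 4.00: 13; 8.00: 19; 10.0: 23; 15.0: 38

(scatter of a reading: 2 percentage points)

- the analysis behind the earlier runs scatters by 2 percentage points, standard deviation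
- percentages count the whole charge, also what has not yet gone in
- a reading or a percentage of product counts all its forms, free or not
- no earlier run changes the charge of second catalyst; that part of a forecast is a guess

* ranking by amount of product, in percent of the substrate charged, from high to low, at 30 min (red / blue / teal / grey / ochre / green)
* the amount of product, in percent of the substrate charged of the flask you put first, at 30 min
* the amount of product, in percent of the substrate charged of the flask you put last, at 30 min

**Dosing end.** Spring, noon and autumn, from 13 mM to 63 mM of substrate, all read 11% at 8.00 min, so within the scatter of 2 percentage points these runs look first order in substrate. Noon's 11% at 8.00 min comes from the first portion, a quarter of the charge. Taking product as reacted substrate, that portion was 44.0% consumed, and first-order decay then gives a rate constant, read from this one scattered reading, of 0.0725 min⁻¹ at 0.12 mM of free catalyst. Summing the 4 portions, each aged from its addition to 30 min, I get a dosing figure of 66.8%.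

**Two neighbours.** Teal and red share the coupling partner, the free catalyst and the interval of 8.0 min, so the dosing figure serves both, but they differ in substrate and second catalyst. Teal's ceiling of 110% stands above the dosing figure, so I expect teal to end near 66.8%. Red's ceiling stands below it, so I expect red to end at 27.5%: of the two ends, take the lower. What red's 0.60 mM of second catalyst does remains a guess, as no earlier run changes that charge.

**The forecast.** It ranks grey > green > ochre > teal > blue > red, with 96% on top and 27% last. On red it reasons from the same ratio: “Red can reach at most 22/80 = 27.5%, and it gets there.”

**The result.** The flasks rank grey > green > teal > ochre > blue > red, which swaps teal and ochre against the forecast, with 96.7% on top.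

    substrate + free catalyst → free catalyst + intermediate (k = 761 L mol⁻¹ min⁻¹)
    coupling partner + second catalyst + intermediate → second catalyst + product (k = 4.77 × 10⁵ L² mol⁻² min⁻¹)
    crystals ⇌ product, rate k3*(cs3 - [product]) while solid is left; crystals form when [product] > cs3 (solubility = 7.90 mM, k = 1.49 min⁻¹)
    free catalyst → spent catalyst (k = 0.0109 min⁻¹)
    2 substrate → homo dimer (k = 0.00207 L mol⁻¹ min⁻¹)

**Red's end.** Red gives 27.5%, equal to its partner ceiling. At 30.0 min its coupling partner stands at 0% of its charge, while 39.3% of the substrate charged sits as intermediate. The same flask with 37 mM of coupling partner has a ceiling of 46.2%, and it gives 46.2%.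

The readings stem from a simulated flask for substances that don't exist; noise was put on by code.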